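## Retrosynthetic overview
1. The target comes from O-debenzylation of the product of a twofold Suzuki coupling. One common (1R,3R)-8-benzyloxy-5-bromo-1,3-dimethyltetrahydroisoquinoline is used twice, and its partner is an unsymmetrical 4,5'-dibromo-2,2'-binaphthalene-1,1'-diol masked as a cyclic silylene.
2. The central 2,2' bond comes from a silicon-tethered dehydrogenative cross-coupling of 4-bromo- and 5-bromo-8-methoxy-6-methyl-1-naphthol (the new step).
3. Both bromonaphthols come from one 3-methoxy-1-tetralone. Brominating after or before loss of MeOH places Br at C4 or at C5.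
4. Key step: the tetralone is made by a radical four-to-six ring expansion of a 1-arylcyclobutanol, itself built from m-cresol methyl ether and 3-methoxycyclobutanone.
5. Ring order: bought benzene ring, then cyclobutanol, then the second carbocycle of each naphthalene, then the temporary seven-membered silylene ring. Separately: aziridine opening (C3), Bischler–Napieralski N-ring closure, trans reduction (C1).

Assumption: the SMILES fixes only the four stereocentres (1R,3R in both isoquinoline units). The two hindered naphthalene–isoquinoline axes are undefined, so they form as HPLC-separable atropo-diastereomers, and the central binaphthyl axis is taken as freely rotating.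

## Route

Step 1
Reactants: 1 m-cresol
Product: 2 3-methylanisole
Conditions: MeI (1.2 equiv), K2CO3, acetone, reflux
Reagents that add atoms: methyl iodide, CI
Why: Williamson ether synthesis (SN2 O-methylation of the phenoxide) installs the methyl ether that stays in the target and directs the next lithiation.

Step 2
Reactants: 2 3-methylanisole; 3 3-methoxycyclobutan-1-one
Product: 5 3-methoxy-1-(2-methoxy-4-methylphenyl)cyclobutan-1-ol (cis/trans mixture), via aryllithium 4 (not isolated)
Conditions: n-BuLi, TMEDA, Et2O, 0 °C to rt; then 3, THF, −78 °C; aq NH4Cl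
Reagents that add atoms: none
Why: Directed ortho-metalation goes mainly to the less hindered ortho site C6 (the minor C2 isomer is removed by chromatography and has no free ortho position for the next step), and 1,2-addition to the strained ketone at −78 °C outruns enolisation; the cis/trans ratio does not matter because this centre is erased later.

Step 3
Reactants: 5 3-methoxy-1-(2-methoxy-4-methylphenyl)cyclobutan-1-ol
Product: 6 (±)-3,8-dimethoxy-6-methyl-3,4-dihydronaphthalen-1(2H)-one
Conditions: AgNO3 (20 mol %), K2S2O8 (2.5 equiv), CH2Cl2/H2O 1:1, 35 °C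
Reagents that add atoms: none
Why: Key ring expansion, a silver-catalysed persulfate radical ring expansion of a 1-arylcyclobutanol: divalent silver generates the alkoxy radical, strain-driven β-scission gives the γ-keto primary radical, this closes onto the only free ortho carbon (homolytic aromatic substitution) and is oxidised back to the arene, so the four-membered ring becomes the six-membered ketone ring; C3 is racemic and is erased in steps 4 and 5.

Step 4
Reactants: 6 (±)-3,8-dimethoxy-6-methyl-3,4-dihydronaphthalen-1(2H)-one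
Product: 8 4-bromo-8-methoxy-6-methylnaphthalen-1-ol, via naphthol 7 (not isolated)
Conditions: p-TsOH·H2O (10 mol %), MeCN, 60 °C; then NBS (1.0 equiv), −20 °C
Reagents that add atoms: N-bromosuccinimide, O=C1CCC(=O)N1Br
Why: Acid-catalysed β-elimination of methanol gives the keto tautomer of the naphthol, which aromatises, and electrophilic aromatic bromination of the free 1-naphthol then goes para to OH (C4) because the phenolic ring reacts with NBS much faster than the anisole ring.

Step 5
Reactants: 6 (±)-3,8-dimethoxy-6-methyl-3,4-dihydronaphthalen-1(2H)-one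
Product: 10 5-bromo-8-methoxy-6-methylnaphthalen-1-ol, via bromotetralone 9 (not isolated)
Conditions: NBS (1.0 equiv), MeCN, 0 °C to rt; then p-TsOH·H2O (10 mol %), 60 °C
Reagents that add atoms: N-bromosuccinimide, O=C1CCC(=O)N1Br
Why: While the ketone ring is still saturated the anisole ring is the only activated arene, so electrophilic aromatic bromination goes para to OMe (C5), and the same acid-catalysed loss of methanol then aromatises to the isomeric bromonaphthol.

Step 6
Reactants: 8 4-bromo-8-methoxy-6-methylnaphthalen-1-ol; 10 5-bromo-8-methoxy-6-methylnaphthalen-1-ol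
Product: 12 [(4-bromo-8-methoxy-6-methylnaphthalen-1-yl)oxy][(5-bromo-8-methoxy-6-methylnaphthalen-1-yl)oxy]diisopropylsilane, via silyl triflate 11 (not isolated)
Conditions: iPr2Si(OTf)2 (1.0 equiv), 2,6-lutidine, CH2Cl2, −78 °C, 8; then 10, −78 °C to rt
Reagents that add atoms: diisopropylsilyl bis(trifluoromethanesulfonate), CC(C)[Si](OS(=O)(=O)C(F)(F)F)(OS(=O)(=O)C(F)(F)F)C(C)C
Why: Stepwise silyl ether formation gives the mixed silaketal, because the bis(triflate) reacts only once at −78 °C (the aryloxysilyl triflate is far more hindered) and the second naphthol then displaces the remaining triflate.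

Step 7
Reactants: 12 mixed bis(naphthyloxy)diisopropylsilane
Product: 13 cyclic diisopropylsilylene ether of 4,5'-dibromo-8,8'-dimethoxy-6,6'-dimethyl-[2,2'-binaphthalene]-1,1'-diol (a dinaphtho-1,3,2-dioxasilepine)
Conditions: PhI(OCOCF3)2 (1.1 equiv), 2,6-di-tert-butylpyridine, (CF3)2CHOH/CH2Cl2 1:4, 5 mM, −40 to 0 °C
Reagents that add atoms: none
Why: Proposed new method: dehydrogenative silicon-tethered cross-coupling of two different 1-naphthols; single-electron oxidation of one siloxynaphthalene by the trivalent iodine reagent in the radical-cation-stabilising fluoroalcohol gives an arene radical cation whose C2 is attacked by C2 of the second siloxynaphthalene, the only nucleophilic carbon the O–Si–O tether can bring within reach (seven-membered transition state; the para carbons are blocked by Br in one half, shielded by the peri Br in the other, and out of reach of the tether), and a second oxidation with loss of two protons restores both arenes, so only the cross ortho–ortho product can form; the closest known reaction types are the oxidative coupling of silyl bis-enol ethers to 1,4-diketones (same tether and ring size), the hypervalent-iodine intramolecular biaryl coupling of phenol ethers and the silicon-tethered palladium-catalysed C–H arylation of aryloxysilanes, none of which has been shown as an oxidative C–H/C–H union of two aryloxy groups on silicon.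

Step 8
Reactants: 14 1-(benzyloxy)-3-bromobenzene; 15 tert-butyl (R)-2-methylaziridine-1-carboxylate
Product: 17 tert-butyl (R)-{1-[3-(benzyloxy)phenyl]propan-2-yl}carbamate, via Grignard reagent 16 (not isolated)
Conditions: Mg, THF; then CuI (10 mol %), 15, THF, −30 °C to rt; aq NH4Cl
Reagents that add atoms: none
Why: Copper-catalysed SN2 ring opening of the activated aziridine by the aryl Grignard reagent occurs at the unsubstituted carbon, so the stereocentre (future C3, R) comes untouched from the chiral pool.

Step 9
Reactants: 17 tert-butyl (R)-{1-[3-(benzyloxy)phenyl]propan-2-yl}carbamate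
Product: 18 tert-butyl (R)-{1-[5-(benzyloxy)-2-bromophenyl]propan-2-yl}carbamate
Conditions: NBS (1.05 equiv), MeCN, 0 °C to rt
Reagents that add atoms: N-bromosuccinimide, O=C1CCC(=O)N1Br
Why: Electrophilic aromatic bromination with NBS in MeCN is para-selective for aryl ethers, and the bromine both blocks the para position for the ring closure and serves later as the coupling handle.

Step 10
Reactants: 18 tert-butyl (R)-{1-[5-(benzyloxy)-2-bromophenyl]propan-2-yl}carbamate
Product: 20 (R)-N-{1-[5-(benzyloxy)-2-bromophenyl]propan-2-yl}acetamide, via amine hydrochloride 19 (not isolated)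
Conditions: HCl (4 M in dioxane), rt; then Et3N, Ac2O, CH2Cl2, 0 °C to rt
Reagents that add atoms: acetic anhydride, CC(=O)OC(C)=O
Why: Acidolysis of the Boc carbamate followed by N-acetylation in the same flask breaks no bond at the stereocentre and brings in C1 and its methyl group.

Step 11
Reactants: 20 (R)-N-{1-[5-(benzyloxy)-2-bromophenyl]propan-2-yl}acetamide
Product: 21 (R)-8-(benzyloxy)-5-bromo-1,3-dimethyl-3,4-dihydroisoquinoline
Conditions: Tf2O (1.1 equiv), 2-chloropyridine (1.2 equiv), CH2Cl2, −78 °C to rt; aq NaHCO3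
Reagents that add atoms: none
Why: Bischler–Napieralski cyclodehydration by electrophilic amide activation gives a nitrilium ion that can attack only the carbon ortho to OBn, since the para carbon carries Br.

Step 12
Reactants: 21 (R)-8-(benzyloxy)-5-bromo-1,3-dimethyl-3,4-dihydroisoquinoline
Product: 22 (1R,3R)-8-(benzyloxy)-5-bromo-1,3-dimethyl-1,2,3,4-tetrahydroisoquinoline
Conditions: AlMe3, then LiAlH4, THF, −78 to 0 °C; aq NaOH
Reagents that add atoms: none
Why: In this substrate-controlled diastereoselective imine reduction, precomplexation of nitrogen with bulky AlMe3 reverses the usual facial preference so that hydride enters syn to the C3 methyl group, which is the established way to trans-1,3-dimethyltetrahydroisoquinolines and sets C1 as R.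

Step 13
Reactants: 22 (1R,3R)-8-(benzyloxy)-5-bromo-1,3-dimethyl-1,2,3,4-tetrahydroisoquinoline (2.6 equiv); 13 cyclic silylene of the dibromobinaphthol
Product: 25 4,5'-bis[(1R,3R)-8-(benzyloxy)-1,3-dimethyl-1,2,3,4-tetrahydroisoquinolin-5-yl]-8,8'-dimethoxy-6,6'-dimethyl-[2,2'-binaphthalene]-1,1'-diol, via pinacol boronate 23 (not isolated), via silylene-bridged quateraryl 24 (not isolated)
Conditions: 22, B2pin2 (2.6 equiv), Pd(OAc)2 (5 mol %), SPhos (10 mol %), KOAc, dioxane, 90 °C; then 13 (1 equiv), aq K3PO4, 100 °C; then TBAF, THF, rt (argon)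
Reagents that add atoms: none
Why: Miyaura borylation followed by a twofold Suzuki–Miyaura coupling uses a bulky dialkylbiarylphosphine that copes with ortho and peri hindrance and leaves the hindered secondary amine alone, and fluoride then removes the silylene; no stereocentre is touched and the two new hindered axes form as separable atropo-diastereomers.

Step 14
Reactants: 25 bis(benzyl ether)
Product: 26 4,5'-bis[(1R,3R)-8-hydroxy-1,3-dimethyl-1,2,3,4-tetrahydroisoquinolin-5-yl]-8,8'-dimethoxy-6,6'-dimethyl-[2,2'-binaphthalene]-1,1'-diol (target)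
Conditions: H2 (1 atm), Pd/C (10 wt %), MeOH/CH2Cl2, rt
Reagents that add atoms: none
Why: Catalytic hydrogenolysis cleaves the two aryl benzyl ethers, reduces back any binaphthylidenedione formed by adventitious air oxidation, and leaves the methyl ethers and the four stereocentres untouched.

## Compound list
1 | m-cresol | Cc1cccc(O)c1 | starting material
2 | 3-methylanisole | COc1cccc(C)c1 | intermediate
3 | 3-methoxycyclobutan-1-one | COC1CC(=O)C1 | starting material
4 | (2-methoxy-4-methylphenyl)lithium | [Li]c1ccc(C)cc1OC | intermediate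
5 | 3-methoxy-1-(2-methoxy-4-methylphenyl)cyclobutan-1-ol (cis/trans) | COC1CC(O)(C1)c1ccc(C)cc1OC | intermediate
6 | (±)-3,8-dimethoxy-6-methyl-3,4-dihydronaphthalen-1(2H)-one | COC1CC(=O)c2c(OC)cc(C)cc2C1 | intermediate
7 | 8-methoxy-6-methylnaphthalen-1-ol | COc1cc(C)cc2cccc(O)c12 | intermediate
8 | 4-bromo-8-methoxy-6-methylnaphthalen-1-ol | COc1cc(C)cc2c(Br)ccc(O)c12 | intermediate
9 | (±)-5-bromo-3,8-dimethoxy-6-methyl-3,4-dihydronaphthalen-1(2H)-one | COC1CC(=O)c2c(OC)cc(C)c(Br)c2C1 | intermediate
10 | 5-bromo-8-methoxy-6-methylnaphthalen-1-ol | COc1cc(C)c(Br)c2cccc(O)c12 | intermediate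
11 | [(4-bromo-8-methoxy-6-methylnaphthalen-1-yl)oxy]diisopropylsilyl triflate | CC(C)[Si](OS(=O)(=O)C(F)(F)F)(Oc1ccc(Br)c2cc(C)cc(OC)c12)C(C)C | intermediate
12 | mixed bis(naphthyloxy)diisopropylsilane | CC(C)[Si](Oc1ccc(Br)c2cc(C)cc(OC)c12)(Oc1cccc2c(Br)c(C)cc(OC)c12)C(C)C | intermediate
13 | cyclic diisopropylsilylene ether of 4,5'-dibromo-8,8'-dimethoxy-6,6'-dimethyl-[2,2'-binaphthalene]-1,1'-diol | CC(C)[Si]1(C(C)C)Oc2c(cc(Br)c3cc(C)cc(OC)c23)-c2ccc3c(Br)c(C)cc(OC)c3c2O1 | intermediate
14 | 1-(benzyloxy)-3-bromobenzene | Brc1cccc(OCc2ccccc2)c1 | starting material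
15 | tert-butyl (R)-2-methylaziridine-1-carboxylate | C[C@@H]1CN1C(=O)OC(C)(C)C | starting material
16 | [3-(benzyloxy)phenyl]magnesium bromide | Br[Mg]c1cccc(OCc2ccccc2)c1 | intermediate
17 | tert-butyl (R)-{1-[3-(benzyloxy)phenyl]propan-2-yl}carbamate | C[C@H](Cc1cccc(OCc2ccccc2)c1)NC(=O)OC(C)(C)C | intermediate
18 | tert-butyl (R)-{1-[5-(benzyloxy)-2-bromophenyl]propan-2-yl}carbamate | C[C@H](Cc1cc(OCc2ccccc2)ccc1Br)NC(=O)OC(C)(C)C | intermediate
19 | (R)-1-[5-(benzyloxy)-2-bromophenyl]propan-2-amine hydrochloride | C[C@H](Cc1cc(OCc2ccccc2)ccc1Br)N.Cl | intermediate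
20 | (R)-N-{1-[5-(benzyloxy)-2-bromophenyl]propan-2-yl}acetamide | C[C@H](Cc1cc(OCc2ccccc2)ccc1Br)NC(C)=O | intermediate
21 | (R)-8-(benzyloxy)-5-bromo-1,3-dimethyl-3,4-dihydroisoquinoline | Brc1ccc(OCc2ccccc2)c2c1C[C@@H](C)N=C2C | intermediate
22 | (1R,3R)-8-(benzyloxy)-5-bromo-1,3-dimethyl-1,2,3,4-tetrahydroisoquinoline | Brc1ccc(OCc2ccccc2)c2c1C[C@@H](C)N[C@@H]2C | intermediate
23 | (1R,3R)-8-(benzyloxy)-1,3-dimethyl-5-(4,4,5,5-tetramethyl-1,3,2-dioxaborolan-2-yl)-1,2,3,4-tetrahydroisoquinoline | CC1(C)OB(OC1(C)C)c1ccc(OCc2ccccc2)c2c1C[C@@H](C)N[C@@H]2C | intermediate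
24 | cyclic diisopropylsilylene ether of 25 | CC(C)[Si]1(C(C)C)Oc2c(cc(-c4ccc(OCc5ccccc5)c5c4C[C@@H](C)N[C@@H]5C)c3cc(C)cc(OC)c23)-c2ccc3c(-c4ccc(OCc5ccccc5)c5c4C[C@@H](C)N[C@@H]5C)c(C)cc(OC)c3c2O1 | intermediate
25 | 4,5'-bis[(1R,3R)-8-(benzyloxy)-1,3-dimethyl-1,2,3,4-tetrahydroisoquinolin-5-yl]-8,8'-dimethoxy-6,6'-dimethyl-[2,2'-binaphthalene]-1,1'-diol | COc1cc(C)cc2c(-c3ccc(OCc7ccccc7)c4c3C[C@@H](C)N[C@@H]4C)cc(-c3ccc4c(-c5ccc(OCc7ccccc7)c6c5C[C@@H](C)N[C@@H]6C)c(C)cc(OC)c4c3O)c(O)c12 | intermediate
26 | 4,5'-bis[(1R,3R)-8-hydroxy-1,3-dimethyl-1,2,3,4-tetrahydroisoquinolin-5-yl]-8,8'-dimethoxy-6,6'-dimethyl-[2,2'-binaphthalene]-1,1'-diol | COc1cc(C)cc2c(-c3ccc(O)c4c3C[C@@H](C)N[C@@H]4C)cc(-c3ccc4c(-c5ccc(O)c6c5C[C@@H](C)N[C@@H]6C)c(C)cc(OC)c4c3O)c(O)c12 | target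

## Totals and risks
Total step count: 14.

Longest linear sequence: 8 (steps 1, 2, 3, 4 or 5, 6, 7, 13, 14).

**Risk 1, step 7 (the proposed new step).**
- The radical cation may lose the silyl group and go on to quinone-type products, or it may couple intermolecularly.
- The fallback uses known chemistry. It sets out from 8 (and uses 10) and comes back at 13.
- NIS in MeCN iodinates 8 ortho to OH, since the para carbon is blocked, and gives 4-bromo-2-iodo-8-methoxy-6-methylnaphthalen-1-ol F1.
- Treating this with iPr2Si(OTf)2 and 2,6-lutidine at −78 °C gives [(4-bromo-2-iodo-8-methoxy-6-methylnaphthalen-1-yl)oxy]diisopropylsilyl triflate F2.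
- Adding 10 then gives the iodinated mixed bis(naphthyloxy)diisopropylsilane F3.
- A silicon-tethered palladium-catalysed intramolecular direct C–H arylation closes the seven-membered ring to 13 (Pd(OAc)2, PCy3·HBF4, pivalic acid, Cs2CO3, toluene, 100 °C).
- In that closure zerovalent palladium inserts into the carbon–iodine bond in preference to the two carbon–bromine bonds.

**Risk 2, step 3.**
- The β-methoxy ketone may lose methanol in the acidic oxidising medium, and the resulting naphthol would be over-oxidised.
- The fallback takes the leaving group out of the oxidative step and makes aromatisation a separate dehydrogenation. It sets out from 4 and comes back at 7 and at 10.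
- Adding 4 to commercial cyclobutanone gives 1-(2-methoxy-4-methylphenyl)cyclobutan-1-ol F4.
- Silver/persulfate ring expansion of this leaving-group-free substrate gives the oxidant-stable 8-methoxy-6-methyl-3,4-dihydronaphthalen-1(2H)-one F5.
- DDQ in refluxing dioxane dehydrogenates it to 7, which is brominated as in step 4.
- Alternatively, NBS in MeCN first gives 5-bromo-8-methoxy-6-methyl-3,4-dihydronaphthalen-1(2H)-one F6, and DDQ then gives 10.

**Risk 3, step 13.**
- Both couplings are hindered, the one next to the methyl group most of all, and protodeboronation of 23 competes.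
- The fallback reverses the polarity. It sets out from 13 (and uses 22) and comes back at 24.
- Twofold bromine–lithium exchange (n-BuLi, THF, −78 °C) gives the 4,5'-dilithiated silylene-bridged binaphthyl F7.
- ZnCl2 converts it into the silylene-bridged binaphthyl-4,5'-diylbis(zinc chloride) F8.
- A twofold Negishi coupling with 22 (Pd2(dba)3, RuPhos, THF, 60 °C) gives 24. Arylzinc reagents tolerate the free hindered NH.
- TBAF then gives 25 as in step 13.

## Further compounds
F1 | step 7 | 4-bromo-2-iodo-8-methoxy-6-methylnaphthalen-1-ol | COc1cc(C)cc2c(Br)cc(I)c(O)c12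
F2 | step 7 | [(4-bromo-2-iodo-8-methoxy-6-methylnaphthalen-1-yl)oxy]diisopropylsilyl triflate | CC(C)[Si](OS(=O)(=O)C(F)(F)F)(Oc1c(I)cc(Br)c2cc(C)cc(OC)c12)C(C)C
F3 | step 7 | iodinated mixed bis(naphthyloxy)diisopropylsilane | CC(C)[Si](Oc1c(I)cc(Br)c2cc(C)cc(OC)c12)(Oc1cccc2c(Br)c(C)cc(OC)c12)C(C)C
F4 | step 3 | 1-(2-methoxy-4-methylphenyl)cyclobutan-1-ol | COc1cc(C)ccc1C1(O)CCC1
F5 | step 3 | 8-methoxy-6-methyl-3,4-dihydronaphthalen-1(2H)-one | COc1cc(C)cc2c1C(=O)CCC2
F6 | step 3 | 5-bromo-8-methoxy-6-methyl-3,4-dihydronaphthalen-1(2H)-one | COc1cc(C)c(Br)c2c1C(=O)CCC2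
F7 | step 13 | 4,5'-dilithiated silylene-bridged binaphthyl | CC(C)[Si]1(C(C)C)Oc2c(cc([Li])c3cc(C)cc(OC)c23)-c2ccc3c([Li])c(C)cc(OC)c3c2O1
F8 | step 13 | silylene-bridged binaphthyl-4,5'-diylbis(zinc chloride) | CC(C)[Si]1(C(C)C)Oc2c(cc([Zn]Cl)c3cc(C)cc(OC)c23)-c2ccc3c([Zn]Cl)c(C)cc(OC)c3c2O1
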